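**Strategy.** The chroman is cut at O1–C2 and C3–C4. C4 is the formyl carbon of a salicylaldehyde, and C2, C3 and the C2 methyl are C3, the C3 methyl and C2 of geranylgeranial, whose C1 is excised afterwards. One amine-catalysed operation joins these two achiral pieces, closes the pyran ring and a bridging lactol ring, and sets the quaternary C2 centre. The precursors are 2-hydroxy-3,6-dimethyl-5-(triisopropylsilyloxy)benzaldehyde and (2E,6E,10E)-geranylgeranial; the silyl ether is used so that the last unmasking needs only fluoride. The step exploits the ortho placement of O1 and C4 on the benzene ring and the isoprenoid branching at C2 (methyl plus chain), which is the head of a β-methyl enal.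

Key step: step 4

Assumption: the (R)-catalyst is assigned as the hand that leads to the 2R centre; if the first run shows the opposite sense, the (S)-catalyst is used with no other change.

Catalyst: (R)-2-{bis[3,5-bis(trifluoromethyl)phenyl](triethylsilyloxy)methyl}pyrrolidine, CC[Si](CC)(CC)OC([C@H]1CCCN1)(c1cc(C(F)(F)F)cc(C(F)(F)F)c1)c1cc(C(F)(F)F)cc(C(F)(F)F)c1, obtained from the commercial prolinol with TESOTf/Et3N.

**Route**

Step 1
Reactants: 1 2,5-dimethylbenzene-1,4-diol (2,5-dimethylhydroquinone)
Product: 2 2,5-dimethyl-4-[(triisopropylsilyl)oxy]phenol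
Conditions: TIPSCl (0.9 equiv), imidazole, DMF, 0 °C to rt; diol in excess
Reagents that add atoms: triisopropylsilyl chloride, CC(C)[Si](Cl)(C(C)C)C(C)C
Why: Mono-silylation (silyl ether formation) of the C2h-symmetric diol, whose two hydroxyls are equivalent, should give one monoether separable from diol and bis-ether, and the triisopropylsilyl group tolerates base, heat and radicals yet leaves with fluoride.

Step 2
Reactants: 2 2,5-dimethyl-4-[(triisopropylsilyl)oxy]phenol
Product: 3 2-hydroxy-3,6-dimethyl-5-[(triisopropylsilyl)oxy]benzaldehyde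
Conditions: MgCl2, Et3N, (CH2O)n, THF, reflux; aqueous HCl work-up
Reagents that add atoms: paraformaldehyde (reacts as formaldehyde), C=O
Why: The magnesium phenoxide directed ortho-formylation (Casnati–Skattebøl reaction) delivers formaldehyde only ortho to the free hydroxyl, where C6 is the single open position, and the bulky silyl ether should resist the methoxide formed.

Step 3
Reactants: 4 (2E,6E,10E)-geranylgeraniol
Product: 5 (2E,6E,10E)-geranylgeranial
Conditions: activated MnO2 (excess), hexane, rt
Reagents that add atoms: none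
Why: MnO2 allylic oxidation converts the primary allylic alcohol into the enal without touching the isolated trisubstituted alkenes.

Step 4
Reactants: 3 2-hydroxy-3,6-dimethyl-5-[(triisopropylsilyl)oxy]benzaldehyde; 5 (2E,6E,10E)-geranylgeranial
Product: 9 bridged tricyclic lactol (chroman numbering: C2 and C4 both R; C2 carries the (3E,7E)-4,8,12-trimethyltrideca-3,7,11-trienyl chain; a CH2–CH(OH)–O bridge runs from C2 to C4 on the face opposite the chain; 5,8-dimethyl; 6-OTIPS; anomeric epimers), via dienamine 6 (not isolated), via iminium benzoate 7 (not isolated), via hydroxy aldehyde 8 (not isolated)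
Conditions: (R)-catalyst (30 mol %), PhCO2H (30 mol %), toluene, rt, argon
Reagents that add atoms: none
Why: The amine condenses with 5 and loss of a proton from the C3 methyl should give the linear 1-amino-1,3-diene 6, whose unsubstituted terminal carbon adds to the formyl group of 3 (vinylogous aldol, C3–C4 bond) and returns the conjugated iminium ion 7. The phenol oxygen of 7 then adds to the iminium β-carbon in a 6-exo-trig oxa-Michael closure of the pyran ring (O1–C2 bond) under the control of the catalyst, which sets C2, and hydrolysis releases 8 and the amine. In 8 the C4 hydroxyl adds to the aldehyde in a 6-exo-trig hemiacetalisation that closes the second ring; only the isomer with the C4 oxygen cis to the acetaldehyde arm can bridge and the earlier steps are reversible, so C4 follows C2, while the anomeric carbon remains a mixture that step 5 erases. The closest known reaction type is the diarylprolinol silyl ether catalysed domino aldol/oxa-Michael annulation of salicylaldehydes with β-methyl enals. The step needs deprotonation at the methyl and not at C4H2 of 5, which the low hindrance of the resulting exo-methylene terminus towards the di-ortho-substituted aldehyde should favour, and it needs the dienamine path to outrun direct oxa-Michael addition to the enal, which the β,β-disubstitution of 5 secures. Geometric isomers of 5 and of 7 interconvert through 6 and therefore converge on one product.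

Step 5
Reactants: 9 bridged tricyclic lactol
Product: 10 (2R,4R)-2,5,8-trimethyl-2-[(3E,7E)-4,8,12-trimethyltrideca-3,7,11-trien-1-yl]-6-[(triisopropylsilyl)oxy]chroman-4-ol
Conditions: RhCl(PPh3)3 (1.1 equiv), degassed toluene, 110 °C, argon; 9 freed of amine beforehand
Reagents that add atoms: none
Why: In this Tsuji–Wilkinson decarbonylation the lactol reacts through its ring-opened hydroxy aldehyde tautomer (the species numbered 8 in step 4, present in ring–chain equilibrium with 9), whose formyl C–H adds to monovalent rhodium, after which CO migrates to the metal and C–H reductive elimination leaves the C2 methyl without touching C2 or C4; the alkyl–rhodium intermediate has no β-hydrogen, and the closed-shell path avoids the 5-exo cyclisation onto the C3′ alkene that a free radical at this carbon would undergo.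

Step 6
Reactants: 10 (2R,4R)-chroman-4-ol
Product: 11 O-[(2R,4R)-2,5,8-trimethyl-2-[(3E,7E)-4,8,12-trimethyltrideca-3,7,11-trien-1-yl]-6-[(triisopropylsilyl)oxy]chroman-4-yl] S-methyl carbonodithioate
Conditions: NaH, THF, 0 °C; CS2; MeI, 0 °C to rt
Reagents that add atoms: carbon disulfide, S=C=S; iodomethane, CI
Why: Xanthate formation (first stage of the Barton–McCombie deoxygenation) proceeds by addition of the sodium alkoxide to CS2 and S-methylation at low temperature, conditions under which the aryl silyl ether and the alkenes are inert.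

Step 7
Reactants: 11 S-methyl xanthate
Product: 12 triisopropyl{[(2R)-2,5,8-trimethyl-2-[(3E,7E)-4,8,12-trimethyltrideca-3,7,11-trien-1-yl]chroman-6-yl]oxy}silane
Conditions: Bu3SnH (3 equiv), Et3B, air (trace), toluene, rt
Reagents that add atoms: none
Why: In the Barton–McCombie reduction the Bu3Sn radical adds to the thiocarbonyl sulfur, β-scission gives the benzylic C4 radical, and hydrogen transfer from Bu3SnH at room temperature (which avoids Chugaev elimination) should outrun the slow 6-exo addition to the C3′ alkene, so C4 becomes CH2 and C2 is untouched.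

Step 8
Reactants: 12 silyl ether of the target
Product: 13 (2R)-2,5,8-trimethyl-2-[(3E,7E)-4,8,12-trimethyltrideca-3,7,11-trien-1-yl]chroman-6-ol (CID5282348)
Conditions: Bu4NF (1.1 equiv), AcOH (1.1 equiv), THF, 0 °C, argon
Reagents that add atoms: none
Why: Fluoride-induced desilylation of the aryl silyl ether, buffered with acetic acid so that the air-sensitive phenoxide does not accumulate, leaves the chroman, the three alkenes and the C2 centre unchanged.

**Compound list**

1 | 2,5-dimethylbenzene-1,4-diol | Cc1cc(O)c(C)cc1O | starting material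
2 | 2,5-dimethyl-4-[(triisopropylsilyl)oxy]phenol | Cc1cc(O[Si](C(C)C)(C(C)C)C(C)C)c(C)cc1O | intermediate
3 | 2-hydroxy-3,6-dimethyl-5-[(triisopropylsilyl)oxy]benzaldehyde | O=Cc1c(C)c(O[Si](C(C)C)(C(C)C)C(C)C)cc(C)c1O | intermediate
4 | (2E,6E,10E)-geranylgeraniol | CC(C)=CCC/C(C)=C/CC/C(C)=C/CC/C(C)=C/CO | starting material
5 | (2E,6E,10E)-geranylgeranial | CC(C)=CCC/C(C)=C/CC/C(C)=C/CC/C(C)=C/C=O | intermediate
6 | dienamine of 5 with the (R)-catalyst, N–CH=CH–C(=CH2)–chain (not isolated) | CC(C)=CCC/C(C)=C/CC/C(C)=C/CCC(=C)/C=C/N1CCC[C@@H]1C(O[Si](CC)(CC)CC)(c1cc(C(F)(F)F)cc(C(F)(F)F)c1)c1cc(C(F)(F)F)cc(C(F)(F)F)c1 | intermediate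
7 | iminium benzoate of the vinylogous aldol adduct, drawn as one of its isomers (not isolated) | CC(C)=CCC/C(C)=C/CC/C(C)=C/CC\C(C[C@@H](O)c1c(C)c(O[Si](C(C)C)(C(C)C)C(C)C)cc(C)c1O)=C/C=[N+]1\CCC[C@@H]1C(O[Si](CC)(CC)CC)(c1cc(C(F)(F)F)cc(C(F)(F)F)c1)c1cc(C(F)(F)F)cc(C(F)(F)F)c1.[O-]C(=O)c1ccccc1 | intermediate
8 | 2-[(2R,4R)-4-hydroxy-5,8-dimethyl-2-[(3E,7E)-4,8,12-trimethyltrideca-3,7,11-trien-1-yl]-6-[(triisopropylsilyl)oxy]chroman-2-yl]acetaldehyde (not isolated) | CC(C)=CCC/C(C)=C/CC/C(C)=C/CC[C@]1(CC=O)C[C@@H](O)c2c(C)c(O[Si](C(C)C)(C(C)C)C(C)C)cc(C)c2O1 | intermediate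
9 | bridged tricyclic lactol, C2 and C4 both R in chroman numbering, anomeric epimers | CC(C)=CCC/C(C)=C/CC/C(C)=C/CC[C@]12C[C@@H](OC(O)C2)c3c(C)c(O[Si](C(C)C)(C(C)C)C(C)C)cc(C)c3O1 | intermediate
10 | (2R,4R)-2,5,8-trimethyl-2-[(3E,7E)-4,8,12-trimethyltrideca-3,7,11-trien-1-yl]-6-[(triisopropylsilyl)oxy]chroman-4-ol | CC(C)=CCC/C(C)=C/CC/C(C)=C/CC[C@]1(C)C[C@@H](O)c2c(C)c(O[Si](C(C)C)(C(C)C)C(C)C)cc(C)c2O1 | intermediate
11 | O-(2R,4R)-chroman-4-yl S-methyl carbonodithioate of 10 | CC(C)=CCC/C(C)=C/CC/C(C)=C/CC[C@]1(C)C[C@@H](OC(=S)SC)c2c(C)c(O[Si](C(C)C)(C(C)C)C(C)C)cc(C)c2O1 | intermediate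
12 | (R)-β-tocotrienol triisopropylsilyl ether | CC(C)=CCC/C(C)=C/CC/C(C)=C/CC[C@]1(C)CCc2c(C)c(O[Si](C(C)C)(C(C)C)C(C)C)cc(C)c2O1 | intermediate
13 | (2R)-2,5,8-trimethyl-2-[(3E,7E)-4,8,12-trimethyltrideca-3,7,11-trien-1-yl]chroman-6-ol | CC(C)=CCC/C(C)=C/CC/C(C)=C/CC[C@]1(C)CCc2c(C)c(O)cc(C)c2O1 | target

**Step count.** Total: 8 steps. Longest linear sequence: 7 steps (1 to 13 through steps 1, 2, 4, 5, 6, 7 and 8).

**Steps most likely to fail**

1. Step 4. Deprotonation may compete at the chain methylene, and the oxa-Michael closure may discriminate the two faces incompletely, so that regio- and enantiocontrol erode. The fallback sets out from 2 and 5 and builds the ring by a phenol–enal annulation. With PhB(OH)2 and catalytic AcOH in refluxing toluene (water removal), the boronate-tethered adduct fragments to an ortho-quinone methide, whose oxa-6π electrocyclisation gives racemic 2,5,8-trimethyl-2-(trienyl)-6-(triisopropylsilyloxy)-2H-chromene F1; here the enal supplies C2 with its methyl and chain directly and no carbon has to be excised. Diimide (2-nitrobenzenesulfonyl hydrazide, Et3N, CH2Cl2, rt) should reduce only the cis-disubstituted C3=C4 bond and give the racemic silyl ether F2. Preparative chromatography on a cellulose tris(3,5-dimethylphenylcarbamate) phase separates the enantiomers, and the (R)-enantiomer is 12, which re-enters at step 8. This fallback gives up catalytic stereocontrol for resolution.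

2. Step 5. The aldehyde is masked as the lactol, so formyl C–H activation may be slow, and forcing temperatures invite alkene migration or β-aryloxy elimination from the alkyl–rhodium intermediate. The fallback sets out from 9 and removes the C4 oxygen before the carbon is excised, so that no lactol can form. NaBH4 in MeOH at 0 °C should reduce the lactol to the diol F3, and PivCl with pyridine at 0 °C should acylate only the primary hydroxyl to give the pivalate F4. NaH, CS2 and MeI then give the xanthate F5, and Bu3SnH with Et3B and a trace of air gives the C4-deoxygenated pivalate F6. i-Bu2AlH at −78 °C frees the primary alcohol F7, and Dess–Martin periodinane buffered with NaHCO3 oxidises it to the free chroman-2-ylacetaldehyde F8. RhCl(PPh3)3 in toluene at 80–110 °C decarbonylates this unmasked aldehyde to 12. The sequence replaces steps 5 to 7 and comes back to the route at 12.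

3. Step 7 (with step 6). The electron-rich benzylic xanthate may ionise (O-to-S rearrangement or elimination), or the C4 radical may add to the C3′ alkene. The fallback sets out from 10 and removes the oxygen without a radical at C4. Burgess reagent in toluene at 60 °C dehydrates the benzylic alcohol to the (R)-2H-chromene F9, which is kept from light to avoid electrocyclic ring opening and loss of configuration. Diimide (2-nitrobenzenesulfonyl hydrazide, Et3N, CH2Cl2, rt) then reduces only the C3=C4 bond and returns the route at 12.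

**Further compounds**

F1 | step 4 | rac-triisopropyl{[2,5,8-trimethyl-2-[(3E,7E)-4,8,12-trimethyltrideca-3,7,11-trien-1-yl]-2H-chromen-6-yl]oxy}silane | CC(C)=CCC/C(C)=C/CC/C(C)=C/CCC1(C)C=Cc2c(C)c(O[Si](C(C)C)(C(C)C)C(C)C)cc(C)c2O1
F2 | step 4 | rac-triisopropyl{[2,5,8-trimethyl-2-[(3E,7E)-4,8,12-trimethyltrideca-3,7,11-trien-1-yl]chroman-6-yl]oxy}silane | CC(C)=CCC/C(C)=C/CC/C(C)=C/CCC1(C)CCc2c(C)c(O[Si](C(C)C)(C(C)C)C(C)C)cc(C)c2O1
F3 | step 5 | (2S,4R)-2-(2-hydroxyethyl)-5,8-dimethyl-2-[(3E,7E)-4,8,12-trimethyltrideca-3,7,11-trien-1-yl]-6-[(triisopropylsilyl)oxy]chroman-4-ol (C2 arranged as in 9) | CC(C)=CCC/C(C)=C/CC/C(C)=C/CC[C@]1(CCO)C[C@@H](O)c2c(C)c(O[Si](C(C)C)(C(C)C)C(C)C)cc(C)c2O1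
F4 | step 5 | primary pivalate of F3 | CC(C)=CCC/C(C)=C/CC/C(C)=C/CC[C@]1(CCOC(=O)C(C)(C)C)C[C@@H](O)c2c(C)c(O[Si](C(C)C)(C(C)C)C(C)C)cc(C)c2O1
F5 | step 5 | C4 S-methyl xanthate of F4 | CC(C)=CCC/C(C)=C/CC/C(C)=C/CC[C@]1(CCOC(=O)C(C)(C)C)C[C@@H](OC(=S)SC)c2c(C)c(O[Si](C(C)C)(C(C)C)C(C)C)cc(C)c2O1
F6 | step 5 | 2-[(2R)-5,8-dimethyl-2-[(3E,7E)-4,8,12-trimethyltrideca-3,7,11-trien-1-yl]-6-[(triisopropylsilyl)oxy]chroman-2-yl]ethyl pivalate | CC(C)=CCC/C(C)=C/CC/C(C)=C/CC[C@]1(CCOC(=O)C(C)(C)C)CCc2c(C)c(O[Si](C(C)C)(C(C)C)C(C)C)cc(C)c2O1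
F7 | step 5 | 2-[(2R)-5,8-dimethyl-2-[(3E,7E)-4,8,12-trimethyltrideca-3,7,11-trien-1-yl]-6-[(triisopropylsilyl)oxy]chroman-2-yl]ethanol | CC(C)=CCC/C(C)=C/CC/C(C)=C/CC[C@]1(CCO)CCc2c(C)c(O[Si](C(C)C)(C(C)C)C(C)C)cc(C)c2O1
F8 | step 5 | 2-[(2R)-5,8-dimethyl-2-[(3E,7E)-4,8,12-trimethyltrideca-3,7,11-trien-1-yl]-6-[(triisopropylsilyl)oxy]chroman-2-yl]acetaldehyde | CC(C)=CCC/C(C)=C/CC/C(C)=C/CC[C@]1(CC=O)CCc2c(C)c(O[Si](C(C)C)(C(C)C)C(C)C)cc(C)c2O1
F9 | step 7 | triisopropyl{[(2R)-2,5,8-trimethyl-2-[(3E,7E)-4,8,12-trimethyltrideca-3,7,11-trien-1-yl]-2H-chromen-6-yl]oxy}silane | CC(C)=CCC/C(C)=C/CC/C(C)=C/CC[C@]1(C)C=Cc2c(C)c(O[Si](C(C)C)(C(C)C)C(C)C)cc(C)c2O1
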